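**Plan**

- Ring and atom labels: ring A is the benzo ring of the 2,3-dihydro-1,4-benzodioxine (O1, C2, C3, O4), ring B the catechol aryl on C2, ring C the biphenyl. Enabling feature: the five allyl groups sit on C7 of ring A, on C4 of both phenoxy rings and on C5 and C5' of ring C, each through an aryl C(sp2)–CH2 bond at an unhindered position, and they are the only alkenes. The retrosynthesis therefore cuts these five bonds first and carries five aryl bromides in their place (pentabromide 22).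
- Further cuts, in order: the CH2–O bond to ring C (Mitsunobu), the benzylic C2–O1 bond of the dioxane (acid-catalysed closure), the C2–C3 bond (Evans aldol), the O4–CH2 bond (Williamson) and the two diaryl ether bonds (Chan–Lam on ring B, SNAr on ring A).
- Forward: ring-B aldehyde 6 from methyl gallate, with the catechol held as a diphenylmethylene ketal that also leaves only one hydroxyl free for the arylation. Ring-A imide 14 comes from 4-bromo-2,6-difluorobenzaldehyde, whose formyl carbon is excised by a Dakin oxidation to unmask the central oxygen O4.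
- The aldol joins A and B; reduction, deallylation and acid closure build the dioxane, the only ring made; ring C is then attached, the five allyl groups are installed and the acetals are hydrolysed.
- Stereochemistry: C3 comes from the (S)-4-benzyloxazolidinone in the boron aldol. C2 is set trans to C3 in the reversible ring closure, giving (2R,3R).

Key step: step 15

Assumption: (4S)-4-benzyl-3-(chloroacetyl)-1,3-oxazolidin-2-one (13) is taken as a purchasable reagent; otherwise it is one N-acylation of (S)-4-benzyloxazolidin-2-one with chloroacetyl chloride.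

**Route**

Step 1
Reactants: 1 methyl gallate
Product: 2 methyl 7-hydroxy-2,2-diphenyl-1,3-benzodioxole-5-carboxylate
Conditions: Ph2CCl2, neat, 180 °C
Reagents that add atoms: dichlorodiphenylmethane, ClC(Cl)(c1ccccc1)c1ccccc1
Why: Ketalisation; the geminal dichloride can only bridge two adjacent hydroxyls and the two possible pairs in methyl gallate are equivalent, so one five-membered ketal with a single free phenol should result.

Step 2
Reactants: 2 methyl 7-hydroxy-2,2-diphenyl-1,3-benzodioxole-5-carboxylate; 3 4-bromophenylboronic acid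
Product: 4 methyl 7-(4-bromophenoxy)-2,2-diphenyl-1,3-benzodioxole-5-carboxylate
Conditions: Cu(OAc)2 (divalent copper, 1 equiv), pyridine, 4 Å MS, CH2Cl2, air, rt
Reagents that add atoms: none
Why: Chan–Lam O-arylation of the only free phenol at room temperature, under which the aryl bromide of the boronic acid is not activated.

Step 3
Reactants: 4 methyl 7-(4-bromophenoxy)-2,2-diphenyl-1,3-benzodioxole-5-carboxylate
Product: 5 [7-(4-bromophenoxy)-2,2-diphenyl-1,3-benzodioxol-5-yl]methanol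
Conditions: i-Bu2AlH (2.5 equiv), CH2Cl2, −78 → 0 °C
Reagents that add atoms: none
Why: Hydride reduction of the aryl ester to the benzylic alcohol; aryl bromide, diaryl ether and ketal are inert to i-Bu2AlH at low temperature.

Step 4
Reactants: 5 [7-(4-bromophenoxy)-2,2-diphenyl-1,3-benzodioxol-5-yl]methanol
Product: 6 7-(4-bromophenoxy)-2,2-diphenyl-1,3-benzodioxole-5-carbaldehyde
Conditions: MnO2 (excess), CH2Cl2, rt
Reagents that add atoms: none
Why: Selective benzylic alcohol oxidation with MnO2, which stops at the aldehyde.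

Step 5
Reactants: 7 4-bromo-2,6-difluorobenzaldehyde; 8 4-bromophenol
Product: 9 4-bromo-2-(4-bromophenoxy)-6-fluorobenzaldehyde
Conditions: K2CO3, DMF, 0 °C → rt
Reagents that add atoms: none
Why: SNAr; both fluorides are ortho to the formyl group, one is displaced by the phenoxide, the new aryloxy donor slows a second substitution, and fluoride leaves far faster than the para bromide.

Step 6
Reactants: 9 4-bromo-2-(4-bromophenoxy)-6-fluorobenzaldehyde
Product: 10 4-bromo-2-(4-bromophenoxy)-6-(prop-2-enyloxy)benzaldehyde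
Conditions: allyl alcohol, NaH, THF, 0 °C; then 9, 0 → 50 °C
Reagents that add atoms: allyl alcohol, C=CCO
Why: SNAr of the remaining formyl-activated fluoride by sodium allyloxide; the allyl ether masks the oxygen that becomes O1.

Step 7
Reactants: 10 4-bromo-2-(4-bromophenoxy)-6-(prop-2-enyloxy)benzaldehyde
Product: 12 4-bromo-2-(4-bromophenoxy)-6-(prop-2-enyloxy)phenol, via aryl formate 11 (not isolated)
Conditions: 30% aq H2O2, H2SO4 (cat.), MeOH, rt
Reagents that add atoms: hydrogen peroxide, OO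
Why: Acid-catalysed Dakin oxidation (Baeyer–Villiger-type aryl migration); two ortho oxygen donors favour aryl migration, the formate is methanolysed in the flask, and H2O2 without a peracid leaves the allyl ether alone.

Step 8
Reactants: 12 4-bromo-2-(4-bromophenoxy)-6-(prop-2-enyloxy)phenol; 13 (4S)-4-benzyl-3-(chloroacetyl)-1,3-oxazolidin-2-one
Product: 14 (4S)-4-benzyl-3-{[4-bromo-2-(4-bromophenoxy)-6-(prop-2-enyloxy)phenoxy]acetyl}-1,3-oxazolidin-2-one
Conditions: K2CO3, NaI (cat.), acetone, rt → 45 °C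
Reagents that add atoms: none
Why: Williamson etherification; SN2 displacement at the α-chloroacyl carbon, accelerated by iodide (Finkelstein), should outrun attack of the hindered phenoxide at the imide carbonyl.

Step 9
Reactants: 14 (4S)-4-benzyl-3-{[4-bromo-2-(4-bromophenoxy)-6-(prop-2-enyloxy)phenoxy]acetyl}-1,3-oxazolidin-2-one; 6 7-(4-bromophenoxy)-2,2-diphenyl-1,3-benzodioxole-5-carbaldehyde
Product: 16 (4S)-4-benzyl-3-[(2S,3R)-2-[4-bromo-2-(4-bromophenoxy)-6-(prop-2-enyloxy)phenoxy]-3-[7-(4-bromophenoxy)-2,2-diphenyl-1,3-benzodioxol-5-yl]-3-hydroxypropanoyl]-1,3-oxazolidin-2-one, via Z boron enolate 15 (not isolated)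
Conditions: n-Bu2BOTf, i-Pr2NEt, CH2Cl2, −78 → 0 °C; then 6, −78 → 0 °C; pH 7 buffer, MeOH, 30% H2O2, 0 °C
Reagents that add atoms: none
Why: Evans syn aldol; the Z dibutylboron enolate reacts through a closed chair transition state on the face away from the auxiliary benzyl group, setting the α-carbon S (it becomes C3, R once reduction changes the priorities) and the carbinol carbon R.

Step 10
Reactants: 16 (4S)-4-benzyl-3-[(2S,3R)-2-[4-bromo-2-(4-bromophenoxy)-6-(prop-2-enyloxy)phenoxy]-3-[7-(4-bromophenoxy)-2,2-diphenyl-1,3-benzodioxol-5-yl]-3-hydroxypropanoyl]-1,3-oxazolidin-2-one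
Product: 17 (1R,2R)-2-[4-bromo-2-(4-bromophenoxy)-6-(prop-2-enyloxy)phenoxy]-1-[7-(4-bromophenoxy)-2,2-diphenyl-1,3-benzodioxol-5-yl]propane-1,3-diol
Conditions: LiBH4, MeOH (1 equiv), THF, 0 °C
Reagents that add atoms: none
Why: Reductive cleavage of the N-acyloxazolidinone to the primary alcohol, which releases the auxiliary and does not touch either stereocentre.

Step 11
Reactants: 17 (1R,2R)-2-[4-bromo-2-(4-bromophenoxy)-6-(prop-2-enyloxy)phenoxy]-1-[7-(4-bromophenoxy)-2,2-diphenyl-1,3-benzodioxol-5-yl]propane-1,3-diol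
Product: 18 (1R,2R)-2-[4-bromo-2-(4-bromophenoxy)-6-hydroxyphenoxy]-1-[7-(4-bromophenoxy)-2,2-diphenyl-1,3-benzodioxol-5-yl]propane-1,3-diol
Conditions: Pd(PPh3)4 (5 mol %), morpholine, THF, rt
Reagents that add atoms: none
Why: Deallylation of the aryl allyl ether catalysed by zerovalent palladium (Tsuji–Trost type), with morpholine trapping the π-allyl complex; at room temperature Pd(PPh3)4 should not insert into the aryl bromides.

Step 12
Reactants: 18 (1R,2R)-2-[4-bromo-2-(4-bromophenoxy)-6-hydroxyphenoxy]-1-[7-(4-bromophenoxy)-2,2-diphenyl-1,3-benzodioxol-5-yl]propane-1,3-diol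
Product: 19 {(2R,3R)-6-bromo-8-(4-bromophenoxy)-3-[7-(4-bromophenoxy)-2,2-diphenyl-1,3-benzodioxol-5-yl]-2,3-dihydro-1,4-benzodioxin-2-yl}methanol
Conditions: TsOH·H2O (10 mol %), 4 Å MS, toluene, 80 °C
Reagents that add atoms: none
Why: Acid-catalysed dehydrative etherification (SN1), the classical closure of β-aryl ether alcohols to 2-aryl-1,4-benzodioxanes; the benzylic hydroxyl para to a dioxole oxygen ionises, the ortho phenol closes the six-membered ring, and because this C–O bond re-ionises the diequatorial trans isomer should accumulate, so the untouched C3 fixes C2 as R, while the ketal should survive anhydrous catalytic acid.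

Step 13
Reactants: 20 5,5'-dibromo-2,2'-biphenol
Product: 21 5,5'-dibromo-2'-(methoxymethoxy)biphenyl-2-ol
Conditions: 20 (2 equiv), MOMCl (1 equiv), i-Pr2NEt, CH2Cl2, 0 °C
Reagents that add atoms: chloromethyl methyl ether, COCCl
Why: Statistical mono-etherification of a symmetric biphenol; excess 20 suppresses the bis-ether and is recovered.

Step 14
Reactants: 19 {(2R,3R)-6-bromo-8-(4-bromophenoxy)-3-[7-(4-bromophenoxy)-2,2-diphenyl-1,3-benzodioxol-5-yl]-2,3-dihydro-1,4-benzodioxin-2-yl}methanol; 21 5,5'-dibromo-2'-(methoxymethoxy)biphenyl-2-ol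
Product: 22 (2R,3R)-7-bromo-5-(4-bromophenoxy)-2-[7-(4-bromophenoxy)-2,2-diphenyl-1,3-benzodioxol-5-yl]-3-({[5,5'-dibromo-2'-(methoxymethoxy)biphenyl-2-yl]oxy}methyl)-2,3-dihydro-1,4-benzodioxine
Conditions: PPh3, DIAD, THF, 0 °C → rt
Reagents that add atoms: none
Why: Mitsunobu etherification; the only hydroxyl of 19 is primary and is displaced by the phenoxide of 21 without involving C2 or C3.

Step 15
Reactants: 22 (2R,3R)-7-bromo-5-(4-bromophenoxy)-2-[7-(4-bromophenoxy)-2,2-diphenyl-1,3-benzodioxol-5-yl]-3-({[5,5'-dibromo-2'-(methoxymethoxy)biphenyl-2-yl]oxy}methyl)-2,3-dihydro-1,4-benzodioxine; 23 allyltributylstannane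
Product: 24 (2R,3R)-2-[2,2-diphenyl-7-(4-prop-2-enylphenoxy)-1,3-benzodioxol-5-yl]-3-({[2'-(methoxymethoxy)-5,5'-di(prop-2-enyl)biphenyl-2-yl]oxy}methyl)-7-(prop-2-enyl)-5-(4-prop-2-enylphenoxy)-2,3-dihydro-1,4-benzodioxine
Conditions: 23 (7.5 equiv), Pd(PPh3)4 (20 mol %), CsF (10 equiv), degassed DMF, 80 °C, 3 h
Reagents that add atoms: none
Why: At each of the five C–Br bonds zerovalent palladium undergoes oxidative addition, fluoride-assisted transmetalation delivers the allyl group from tin, and reductive elimination forms the aryl–CH2 bond and returns the catalyst. The closest known reaction is the Stille (Migita–Kosugi) allylation of aryl bromides, here run at five independent sites of one molecule. No ring is closed and no stereocentre is formed; C2 and C3, the ketal, the MOM ether and all aryl ethers are spectators. The step needs complete fivefold conversion without migration of the allyl double bond into conjugation and without hydrodebromination. The substrate helps because every bromide sits on a ring carbon flanked by two hydrogens, para or meta to an ether oxygen, and no free phenol is present to form a phenoxide. CsF removes the tin as insoluble Bu3SnF and speeds transmetalation, so temperature and time can be kept low enough to limit palladium hydride isomerisation.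

Step 16
Reactants: 24 (2R,3R)-2-[2,2-diphenyl-7-(4-prop-2-enylphenoxy)-1,3-benzodioxol-5-yl]-3-({[2'-(methoxymethoxy)-5,5'-di(prop-2-enyl)biphenyl-2-yl]oxy}methyl)-7-(prop-2-enyl)-5-(4-prop-2-enylphenoxy)-2,3-dihydro-1,4-benzodioxine
Product: 25 5-[(2R,3R)-3-({[2'-hydroxy-5,5'-di(prop-2-enyl)biphenyl-2-yl]oxy}methyl)-7-(prop-2-enyl)-5-(4-prop-2-enylphenoxy)-2,3-dihydro-1,4-benzodioxin-2-yl]-3-(4-prop-2-enylphenoxy)benzene-1,2-diol (CNP0231734.1)
Conditions: 3 M aq HCl, MeOH/THF, 55 °C
Reagents that add atoms: none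
Why: Acid hydrolysis of both acetal-type protecting groups (aryl MOM ether and diphenylmethylene ketal) under conditions that should not protonate isolated terminal alkenes; the trans dioxane is the thermodynamic isomer and so is not at risk.

**Compound list**

1 | methyl gallate | COC(=O)c1cc(O)c(O)c(O)c1 | starting material
2 | methyl 7-hydroxy-2,2-diphenyl-1,3-benzodioxole-5-carboxylate | COC(=O)c1cc(O)c2OC(c3ccccc3)(c3ccccc3)Oc2c1 | intermediate
3 | 4-bromophenylboronic acid | OB(O)c1ccc(Br)cc1 | starting material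
4 | methyl 7-(4-bromophenoxy)-2,2-diphenyl-1,3-benzodioxole-5-carboxylate | COC(=O)c1cc(Oc2ccc(Br)cc2)c2OC(c3ccccc3)(c3ccccc3)Oc2c1 | intermediate
5 | [7-(4-bromophenoxy)-2,2-diphenyl-1,3-benzodioxol-5-yl]methanol | OCc1cc(Oc2ccc(Br)cc2)c2OC(c3ccccc3)(c3ccccc3)Oc2c1 | intermediate
6 | 7-(4-bromophenoxy)-2,2-diphenyl-1,3-benzodioxole-5-carbaldehyde | O=Cc1cc(Oc2ccc(Br)cc2)c2OC(c3ccccc3)(c3ccccc3)Oc2c1 | intermediate
7 | 4-bromo-2,6-difluorobenzaldehyde | O=Cc1c(F)cc(Br)cc1F | starting material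
8 | 4-bromophenol | Oc1ccc(Br)cc1 | starting material
9 | 4-bromo-2-(4-bromophenoxy)-6-fluorobenzaldehyde | O=Cc1c(F)cc(Br)cc1Oc1ccc(Br)cc1 | intermediate
10 | 4-bromo-2-(4-bromophenoxy)-6-(prop-2-enyloxy)benzaldehyde | O=Cc1c(OCC=C)cc(Br)cc1Oc1ccc(Br)cc1 | intermediate
11 | 4-bromo-2-(4-bromophenoxy)-6-(prop-2-enyloxy)phenyl formate | O=COc1c(OCC=C)cc(Br)cc1Oc1ccc(Br)cc1 | intermediate
12 | 4-bromo-2-(4-bromophenoxy)-6-(prop-2-enyloxy)phenol | Oc1c(OCC=C)cc(Br)cc1Oc1ccc(Br)cc1 | intermediate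
13 | (4S)-4-benzyl-3-(chloroacetyl)-1,3-oxazolidin-2-one | O=C(CCl)N1[C@@H](Cc2ccccc2)COC1=O | starting material
14 | (4S)-4-benzyl-3-{[4-bromo-2-(4-bromophenoxy)-6-(prop-2-enyloxy)phenoxy]acetyl}-1,3-oxazolidin-2-one | O=C(COc1c(OCC=C)cc(Br)cc1Oc1ccc(Br)cc1)N1[C@@H](Cc2ccccc2)COC1=O | intermediate
15 | Z dibutylboron enolate of 14 | CCCCB(CCCC)O/C(=C\Oc1c(OCC=C)cc(Br)cc1Oc1ccc(Br)cc1)N1[C@@H](Cc2ccccc2)COC1=O | intermediate
16 | (4S)-4-benzyl-3-[(2S,3R)-2-[4-bromo-2-(4-bromophenoxy)-6-(prop-2-enyloxy)phenoxy]-3-[7-(4-bromophenoxy)-2,2-diphenyl-1,3-benzodioxol-5-yl]-3-hydroxypropanoyl]-1,3-oxazolidin-2-one | O=C([C@@H](Oc1c(OCC=C)cc(Br)cc1Oc1ccc(Br)cc1)[C@H](O)c1cc(Oc2ccc(Br)cc2)c2OC(c3ccccc3)(c3ccccc3)Oc2c1)N1[C@@H](Cc2ccccc2)COC1=O | intermediate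
17 | (1R,2R)-2-[4-bromo-2-(4-bromophenoxy)-6-(prop-2-enyloxy)phenoxy]-1-[7-(4-bromophenoxy)-2,2-diphenyl-1,3-benzodioxol-5-yl]propane-1,3-diol | OC[C@@H](Oc1c(OCC=C)cc(Br)cc1Oc1ccc(Br)cc1)[C@H](O)c1cc(Oc2ccc(Br)cc2)c2OC(c3ccccc3)(c3ccccc3)Oc2c1 | intermediate
18 | (1R,2R)-2-[4-bromo-2-(4-bromophenoxy)-6-hydroxyphenoxy]-1-[7-(4-bromophenoxy)-2,2-diphenyl-1,3-benzodioxol-5-yl]propane-1,3-diol | OC[C@@H](Oc1c(O)cc(Br)cc1Oc1ccc(Br)cc1)[C@H](O)c1cc(Oc2ccc(Br)cc2)c2OC(c3ccccc3)(c3ccccc3)Oc2c1 | intermediate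
19 | {(2R,3R)-6-bromo-8-(4-bromophenoxy)-3-[7-(4-bromophenoxy)-2,2-diphenyl-1,3-benzodioxol-5-yl]-2,3-dihydro-1,4-benzodioxin-2-yl}methanol | Brc1ccc(Oc2cc([C@H]3Oc4cc(Br)cc(Oc5ccc(Br)cc5)c4O[C@@H]3CO)cc3OC(c4ccccc4)(c4ccccc4)Oc23)cc1 | intermediate
20 | 5,5'-dibromo-2,2'-biphenol | Oc1ccc(Br)cc1-c1cc(Br)ccc1O | starting material
21 | 5,5'-dibromo-2'-(methoxymethoxy)biphenyl-2-ol | COCOc1ccc(Br)cc1-c1cc(Br)ccc1O | intermediate
22 | (2R,3R)-7-bromo-5-(4-bromophenoxy)-2-[7-(4-bromophenoxy)-2,2-diphenyl-1,3-benzodioxol-5-yl]-3-({[5,5'-dibromo-2'-(methoxymethoxy)biphenyl-2-yl]oxy}methyl)-2,3-dihydro-1,4-benzodioxine | Brc1ccc(Oc2cc([C@H]3Oc4cc(Br)cc(Oc5ccc(Br)cc5)c4O[C@@H]3COc3ccc(Br)cc3-c3cc(Br)ccc3OCOC)cc3OC(c4ccccc4)(c4ccccc4)Oc23)cc1 | intermediate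
23 | allyltributylstannane | C=CC[Sn](CCCC)(CCCC)CCCC | starting material
24 | (2R,3R)-2-[2,2-diphenyl-7-(4-prop-2-enylphenoxy)-1,3-benzodioxol-5-yl]-3-({[2'-(methoxymethoxy)-5,5'-di(prop-2-enyl)biphenyl-2-yl]oxy}methyl)-7-(prop-2-enyl)-5-(4-prop-2-enylphenoxy)-2,3-dihydro-1,4-benzodioxine | C=CCc1ccc(Oc2cc([C@H]3Oc4cc(CC=C)cc(Oc5ccc(CC=C)cc5)c4O[C@@H]3COc3ccc(CC=C)cc3-c3cc(CC=C)ccc3OCOC)cc3OC(c4ccccc4)(c4ccccc4)Oc23)cc1 | intermediate
25 | 5-[(2R,3R)-3-({[2'-hydroxy-5,5'-di(prop-2-enyl)biphenyl-2-yl]oxy}methyl)-7-(prop-2-enyl)-5-(4-prop-2-enylphenoxy)-2,3-dihydro-1,4-benzodioxin-2-yl]-3-(4-prop-2-enylphenoxy)benzene-1,2-diol | C=CCc1ccc(Oc2cc([C@H]3Oc4cc(CC=C)cc(Oc5ccc(CC=C)cc5)c4O[C@@H]3COc3ccc(CC=C)cc3-c3cc(CC=C)ccc3O)cc(O)c2O)cc1 | target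

**Step count and risks**

Total step count: 16. Longest linear sequence: 11 steps (steps 1–4, 9–12, 14–16; the branch from 7 through steps 5–8 is equally long).

Steps most likely to fail:

1. Step 15. The fivefold coupling may stop short of full conversion, the allyl double bonds may migrate into conjugation under prolonged heating, or bromides may be reduced. Fallback: setting out from 22, the five bonds would be formed by Suzuki–Miyaura coupling with allylboronic acid pinacol ester (PdCl2(dppf), a divalent palladium precatalyst, CsF, THF, reflux), where transmetalation from the fluoroborate does not depend on tin. The route is rejoined at 24, and no new compound arises (F0).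

2. Step 12. The diphenylmethylene ketal may erode under the acid, equilibration to the trans ring may be incomplete, or the benzylic cation may fragment the side chain before the phenol traps it. Fallback: setting out from 18, the ketal is given up on purpose. Heating in AcOH/6 M aq HCl at 70 °C hydrolyses the ketal and closes the ring; with the para hydroxyl of ring B free, the C2–O1 bond opens and recloses through a para-quinone methide, which makes equilibration to trans easy, and should give 5-[(2R,3R)-7-bromo-5-(4-bromophenoxy)-3-(hydroxymethyl)-2,3-dihydro-1,4-benzodioxin-2-yl]-3-(4-bromophenoxy)benzene-1,2-diol F1. MOMCl and K2CO3 in acetone etherify only the two phenols to give {(2R,3R)-6-bromo-8-(4-bromophenoxy)-3-[3-(4-bromophenoxy)-4,5-bis(methoxymethoxy)phenyl]-2,3-dihydro-1,4-benzodioxin-2-yl}methanol F2. Mitsunobu coupling with 21 as in step 14 gives (2R,3R)-7-bromo-5-(4-bromophenoxy)-2-[3-(4-bromophenoxy)-4,5-bis(methoxymethoxy)phenyl]-3-({[5,5'-dibromo-2'-(methoxymethoxy)biphenyl-2-yl]oxy}methyl)-2,3-dihydro-1,4-benzodioxine F3. The fivefold allylation under the conditions of step 15 gives (2R,3R)-2-[4,5-bis(methoxymethoxy)-3-(4-prop-2-enylphenoxy)phenyl]-3-({[2'-(methoxymethoxy)-5,5'-di(prop-2-enyl)biphenyl-2-yl]oxy}methyl)-7-(prop-2-enyl)-5-(4-prop-2-enylphenoxy)-2,3-dihydro-1,4-benzodioxine F4. Finally 2 M HCl in MeOH at 45 °C removes the three MOM groups, and the route is rejoined at 25.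

3. Step 8. The phenoxide may attack the imide carbonyl (acyl transfer with loss of the auxiliary), or the carbonate may cleave the imide, instead of clean O-alkylation. Fallback: setting out from 12, the auxiliary is attached after the ether bond is made. Alkylation with tert-butyl bromoacetate (K2CO3, acetone) gives tert-butyl [4-bromo-2-(4-bromophenoxy)-6-(prop-2-enyloxy)phenoxy]acetate F5. TFA in CH2Cl2 gives [4-bromo-2-(4-bromophenoxy)-6-(prop-2-enyloxy)phenoxy]acetic acid F6. Pivaloyl chloride and Et3N in THF at −20 °C give, in the flask, [4-bromo-2-(4-bromophenoxy)-6-(prop-2-enyloxy)phenoxy]acetic pivalic anhydride F7. Lithiated (4S)-4-benzyl-1,3-oxazolidin-2-one (n-BuLi, THF, −78 °C) acylates at the less hindered carbonyl, and the route is rejoined at 14.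

Further compounds
F0 | step 15 | none | none
F1 | step 12 | 5-[(2R,3R)-7-bromo-5-(4-bromophenoxy)-3-(hydroxymethyl)-2,3-dihydro-1,4-benzodioxin-2-yl]-3-(4-bromophenoxy)benzene-1,2-diol | Brc1ccc(Oc2cc([C@H]3Oc4cc(Br)cc(Oc5ccc(Br)cc5)c4O[C@@H]3CO)cc(O)c2O)cc1
F2 | step 12 | {(2R,3R)-6-bromo-8-(4-bromophenoxy)-3-[3-(4-bromophenoxy)-4,5-bis(methoxymethoxy)phenyl]-2,3-dihydro-1,4-benzodioxin-2-yl}methanol | Brc1ccc(Oc2cc([C@H]3Oc4cc(Br)cc(Oc5ccc(Br)cc5)c4O[C@@H]3CO)cc(OCOC)c2OCOC)cc1
F3 | step 12 | (2R,3R)-7-bromo-5-(4-bromophenoxy)-2-[3-(4-bromophenoxy)-4,5-bis(methoxymethoxy)phenyl]-3-({[5,5'-dibromo-2'-(methoxymethoxy)biphenyl-2-yl]oxy}methyl)-2,3-dihydro-1,4-benzodioxine | Brc1ccc(Oc2cc([C@H]3Oc4cc(Br)cc(Oc5ccc(Br)cc5)c4O[C@@H]3COc3ccc(Br)cc3-c3cc(Br)ccc3OCOC)cc(OCOC)c2OCOC)cc1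
F4 | step 12 | (2R,3R)-2-[4,5-bis(methoxymethoxy)-3-(4-prop-2-enylphenoxy)phenyl]-3-({[2'-(methoxymethoxy)-5,5'-di(prop-2-enyl)biphenyl-2-yl]oxy}methyl)-7-(prop-2-enyl)-5-(4-prop-2-enylphenoxy)-2,3-dihydro-1,4-benzodioxine | C=CCc1ccc(Oc2cc([C@H]3Oc4cc(CC=C)cc(Oc5ccc(CC=C)cc5)c4O[C@@H]3COc3ccc(CC=C)cc3-c3cc(CC=C)ccc3OCOC)cc(OCOC)c2OCOC)cc1
F5 | step 8 | tert-butyl [4-bromo-2-(4-bromophenoxy)-6-(prop-2-enyloxy)phenoxy]acetate | CC(C)(C)OC(=O)COc1c(OCC=C)cc(Br)cc1Oc1ccc(Br)cc1
F6 | step 8 | [4-bromo-2-(4-bromophenoxy)-6-(prop-2-enyloxy)phenoxy]acetic acid | OC(=O)COc1c(OCC=C)cc(Br)cc1Oc1ccc(Br)cc1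
F7 | step 8 | [4-bromo-2-(4-bromophenoxy)-6-(prop-2-enyloxy)phenoxy]acetic pivalic anhydride | CC(C)(C)C(=O)OC(=O)COc1c(OCC=C)cc(Br)cc1Oc1ccc(Br)cc1
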